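## The problem

Pestalone F (27) is a benzophenone whose carbonyl group is flanked by four ortho substituents. Ring A carries C2 OH and C6 OCH3 beside C3 Cl and C4 CH3; ring B is hexasubstituted (C1' ketone, C2' CHO, C3' OH, C4' H, C5' OH, C6' prenyl). The synthesis must therefore make a very crowded diaryl ketone and place five different groups around ring B in a fixed order, which substitution of a preformed resorcinol cannot be trusted to do. There is no stereocentre in 27; a carbinol at the future ketone carbon can be carried as a racemate and is erased by oxidation, so no stereocentre has to control another. Three features are fragile. The ortho-aroylbenzaldehyde rearranges under base or nucleophiles by intramolecular hydride transfer (Cannizzaro–Tishchenko) to the isomeric 3-arylphthalide and condenses with amines. The prenyl group beside the C5' phenol closes to a chroman under strong acid and is attacked by electrophilic halogen, and the free phenols are easily oxidised. Ring A adds a regiochemical demand: one chlorine ortho to the phenol although the para position is open, and one methyl ether among four aryl oxygens. The enabling feature is the pattern of ring B: C3'–C6' is the chain of a γ-prenylated acetoacetate (C3' the ester carbon, C5' the ketone carbon, C6' the γ-carbon), and C1'–C2' is a two-carbon unit bearing both carbonyl carbons, that is, an alkyne between an ester and an aryl carbinol. A 1,3-bis(silyloxy)diene and an alkynoate can thus be joined by cycloaddition and aromatised to give ring B with all six substituents in place.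

## Retrosynthesis

**27 to 26 to 24 (no skeletal bond cut).** The three phenols of 27 are taken back to the tris(silyl) ether 26, and both carbonyl groups of 26 to the two carbinols of diol 24. Releasing aldehyde and ketone in one operation is preferred to any sequence with a free hydroxyl beside a carbonyl group, because an ortho-(hydroxybenzyl)benzaldehyde closes to a lactol that is oxidised on to the lactone. Silyl ethers are chosen because they come off with buffered fluoride, which should neither isomerise the keto aldehyde nor cyclise the prenyl phenol. The forward steps must oxidise a hindered diaryl carbinol and a primary benzylic alcohol together (step 13) and then remove three aryl silyl groups without base (step 14).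

**24 to 22 to 21 to 19 (lactone C–O and O–Si bonds).** Diol 24 is the reduction product of phthalide 22, whose lactone carbonyl is the C2' carbon substituent and whose C3 is the future ketone carbon. The phthalide is not a detour. It forms by itself once the carbinol beside the ortho ester is unmasked (19 to 21), and 21 has the same formula as 27 and is its stable isomer. It also offers a stage at which only phenolic hydroxyls are present, so that exactly the three phenols can be silylated (21 to 22). Direct reduction of the open ester 19 would have to act on a doubly ortho-substituted benzoate and would leave four silyl ethers that cannot be told apart. The lactone path costs one more operation, but each step has a single reactive site.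

**19 to 7 + 16 (C2'–C3' and C6'–C1' cut; key step).** Ring B is divided into diene 7 (C3'–C6' with both oxygens and the prenyl group) and alkynoate 16 (C1', C2', the ester carbon and the carbinol carrying ring A). Compared with cutting the aryl–carbinol bond (aryl metal plus aldehyde on a finished ring B), this cut builds the hexasubstituted ring and the crowded junction at C1' in one step from two open-chain pieces. Regiochemistry is decided by polarity: the nucleophilic diene terminus meets the alkyne carbon β to the ester. The ketone must travel as a silylated carbinol, since a ynone would be the stronger acceptor and would reverse the orientation. The forward reaction must tolerate substituents at the bonding termini of both partners, and its work-up must cleave two trimethylsilyl ethers while two tert-butyldimethylsilyl ethers stay.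

**16 to 15 to 12 + 13 (carbinol C–C(sp) bond).** Alkynoate 16 is the silyl ether of propargylic alcohol 15, the adduct of lithiated methyl propiolate 13 with aldehyde 12. Using the propiolate itself brings in the ester in the same step, which saves a later carboxylation. The phenol of 12 is silylated beforehand so that no phenoxide sits beside the new ynoate. The addition has to be run cold because the acetylide is thermally labile.

**12 to 11 to 9 to 8 (formyl C–C bond, then C–Cl bond).** Aldehyde 12 is the silyl ether of salicylaldehyde 11, which comes from chlorophenol 9 by ortho-formylation and 9 from 3-methoxy-5-methylphenol 8 by ortho-chlorination. The order matters. Chlorine placed first at C6 of 8 (ortho to OH, para to OCH3) leaves a single free ortho site, C2 between the two oxygens, for the ortho-specific formylation. Formylation first would go para to the methoxy group. The chlorination has to be steered away from C4, the position para to OH.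

**7 to 5 to 4 to 1 + 2 (γ-carbon–prenyl bond).** Diene 7 is the O-silylated dienolate of silyl enol ether 5, which comes from β-keto ester 4, the γ-prenylation product of methyl acetoacetate 1 with prenyl bromide 2. The dianion alkylation places the prenyl group on the carbon that becomes C6', so no prenylation of an aromatic ring is ever needed.

## Roads not taken

**Alternative 1:** Ring A is cut at the C1–carbonyl bond and at the C2–O bond. Fluoride (CsF) releases a 3-methoxy-5-methyl aryne from silylaryl triflate A2, and nitrile oxide A3 adds across it to give benzisoxazole A1. The nucleophilic oxygen goes to the aryne carbon remote from the methoxy group, which is the orientation the target needs. Later N–O cleavage and imine hydrolysis would unmask the ortho-hydroxy ketone.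
- Merits: the crowded aryl–carbonyl bond is made by a cycloaddition that is little slowed by ortho substituents, and the two ortho bromines of A3 even protect the nitrile oxide from dimerisation. The ketone arrives at its final oxidation level with its phenol neighbour. In this respect the road is better than the chosen plan, which carries the ketone as a carbinol and pays with a reduction–oxidation sequence.
- Weak points: A1 contains neither chlorine, prenyl nor formyl. The two equivalent bromines would have to be exchanged one after the other by halogen–metal exchange. Ring A would have to be chlorinated late, where C3 competes with C5 and, once the prenyl group is present, with the alkene and the very electron-rich ring B. The methoxymethyl ethers require acid at the end, beside the prenyl phenol.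
- Comparison: the chosen plan sets against this that every ring B substituent is fixed in the ring-forming step and that the chlorine is placed in the first step on a simple phenol.

**Alternative 2:** Ring A is built last by a Danheiser benzannulation. Heating cyclobutenone A5 gives a chlorovinylketene, which adds to 1-methoxyalkyne A6 in a (2+2) sense (C1–C2). Ring opening and 6π electrocyclisation (C5–C6 bond, ring A closed) then give phenol A4.
- Merits: chlorine, methyl, methoxy and the free phenol of ring A are placed by construction with no regiochemical choice. That is better than the chosen plan, which relies on catalyst-directed ortho-chlorination in step 4.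
- Weak points: the hard ring is ring B, and here it must be finished beforehand by aromatic substitution (prenyl, hydroxymethyl and carbinol on adjacent carbons), which is the problem the chosen plan avoids. A6 is an acid-sensitive ynol ether with a bulky propargylic substituent, A5 is a labile, non-commercial haloketone, and the methoxymethyl ethers again need acid at the end.
- Comparison: the chosen plan sets against the built-in ring A regiochemistry a cheap commercial ring A phenol, a fallback for its chlorination, and de novo construction of the more demanding ring.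

**Alternative 3:** Ring B is cut at C1'–C2' only. Diketo-dioxinone A8 is folded by base and then acid through an intramolecular aldol condensation and dehydration into benzodioxinone A7. Fluoride would convert A7 into the same phthalide 21 with loss of acetone, so the end games coincide.
- Merits: the ring closure is intramolecular, runs under mild conditions, is not slowed by the crowding at C1', and its regiochemistry is written into the chain. In that respect it is at least as good as the bimolecular cycloaddition.
- Weak points: A8 must be assembled linearly on the valuable ring A fragment. This needs C-acylation with a hindered α-silyloxy arylacetic acid unit and placement of the prenyl group on the carbon between two ketones. The required aldol attacks the most hindered ketone, in competition with O-cyclisation to a pyranone and with retro-Claisen cleavage of the triketo system.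
- Comparison: the chosen plan sets against the easier ring closure two short branches (three and five steps) and a convergent ring-forming step that needs no polyketo intermediate.

Key step: step 9

Assumption: the C2=C3 geometry of 5 and the C1=C2 geometry of 7 are unassigned mixtures and do not matter because both double bonds end in the aromatic ring; every compound with the carbinol stereocentre is racemic. Abbreviations: TBS = tert-butyldimethylsilyl, TBSO = tert-butyldimethylsilyloxy, TMS = trimethylsilyl, TES = triethylsilyl.

## Route

Step 1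
Reactants: 1 methyl acetoacetate; 2 prenyl bromide (1-bromo-3-methylbut-2-ene)
Product: 4 methyl 7-methyl-3-oxooct-6-enoate, via sodium lithium dianion 3 (not isolated)
Conditions: NaH, THF, 0 °C; n-BuLi, 0 °C; then 2, 0 → 23 °C; aq. HCl
Reagents that add atoms: none
Why: γ-Alkylation of a β-keto ester dianion; the second deprotonation creates the more reactive terminal carbanion, which displaces the allylic bromide (SN2) and leaves C2 untouched.

Step 2
Reactants: 4 methyl 7-methyl-3-oxooct-6-enoate
Product: 5 methyl 7-methyl-3-(trimethylsilyloxy)octa-2,6-dienoate (mixture of 2E and 2Z isomers)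
Conditions: Me3SiCl, Et3N, hexane, 23 °C
Reagents that add atoms: chlorotrimethylsilane, C[Si](C)(C)Cl
Why: O-Silylation of the enolisable β-keto ester gives the silyl enol ether; the mixture of geometries is of no consequence.

Step 3
Reactants: 5 methyl 7-methyl-3-(trimethylsilyloxy)octa-2,6-dienoate
Product: 7 (3Z)-1-methoxy-7-methyl-1,3-bis(trimethylsilyloxy)octa-1,3,6-triene, via lithium dienolate 6 (not isolated)
Conditions: LiN(i-Pr)2, THF, −78 °C; Me3SiCl, −78 → 0 °C; used crude
Reagents that add atoms: chlorotrimethylsilane, C[Si](C)(C)Cl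
Why: Kinetic γ-deprotonation of the 3-silyloxy enoate and O-silylation of the ester dienolate give the 1,3-bis(silyloxy)diene; the 3Z geometry places the prenyl CH2 on the outer side of the s-cis diene.

Step 4
Reactants: 8 3-methoxy-5-methylphenol
Product: 9 2-chloro-5-methoxy-3-methylphenol
Conditions: SO2Cl2 (1 equiv, slow addition), i-Bu2NH (cat.), toluene, 23 → 60 °C
Reagents that add atoms: sulfuryl chloride, O=S(=O)(Cl)Cl
Why: Amine-catalysed electrophilic chlorination: the N-chloroamine formed in situ is held by hydrogen bonding to the phenol and delivers chlorine ortho to OH instead of para. Of the two ortho sites, the one para to the methoxy group is the more activated.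

Step 5
Reactants: 9 2-chloro-5-methoxy-3-methylphenol
Product: 11 3-chloro-2-hydroxy-6-methoxy-4-methylbenzaldehyde, via salicyl alcohol 10 (not isolated)
Conditions: (CH2O)n, MgCl2, Et3N, MeCN, reflux; aq. HCl
Reagents that add atoms: paraformaldehyde (reacts as formaldehyde), C=O
Why: Magnesium-mediated ortho-formylation of a phenol: the magnesium phenoxide binds formaldehyde and forms the C–C bond at the only free ortho position, between OH and OCH3. A second formaldehyde oxidises the magnesium salt of 10 by hydride transfer.

Step 6
Reactants: 11 3-chloro-2-hydroxy-6-methoxy-4-methylbenzaldehyde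
Product: 12 2-(TBSO)-3-chloro-6-methoxy-4-methylbenzaldehyde
Conditions: t-BuMe2SiCl, imidazole, DMF, 23 °C
Reagents that add atoms: tert-butyldimethylsilyl chloride, CC(C)(C)[Si](C)(C)Cl
Why: Routine silylation of a phenol; it removes the acidic proton and the phenoxide nucleophile before the acetylide addition.

Step 7
Reactants: 12 2-(TBSO)-3-chloro-6-methoxy-4-methylbenzaldehyde; 13 methyl propiolate
Product: 15 methyl 4-[2-(TBSO)-3-chloro-6-methoxy-4-methylphenyl]-4-hydroxybut-2-ynoate (racemic), via lithium acetylide 14 (not isolated)
Conditions: 13, LiN(i-Pr)2, THF, −78 °C; then 12, −78 °C; AcOH, −78 °C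
Reagents that add atoms: none
Why: 1,2-Addition of a lithium acetylide to an aldehyde; the acetylide is made and used at −78 °C because it decomposes on warming, and the cold acidic quench forestalls silyl migration to the new alkoxide. The new stereocentre forms as a racemate and is removed by oxidation in step 13.

Step 8
Reactants: 15 methyl 4-[2-(TBSO)-3-chloro-6-methoxy-4-methylphenyl]-4-hydroxybut-2-ynoate
Product: 16 methyl 4-(TBSO)-4-[2-(TBSO)-3-chloro-6-methoxy-4-methylphenyl]but-2-ynoate (racemic)
Conditions: t-BuMe2SiOTf, 2,6-lutidine, CH2Cl2, −78 → 0 °C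
Reagents that add atoms: tert-butyldimethylsilyl trifluoromethanesulfonate, CC(C)(C)[Si](C)(C)OS(=O)(=O)C(F)(F)F
Why: Silylation of a hindered secondary alcohol with a silyl triflate; the hindered, non-nucleophilic base avoids amine-induced isomerisation of the γ-hydroxy ynoate to a γ-oxo enoate. Should any silyl group have migrated in step 7, silylation of the free hydroxyl gives the same product.

Step 9
Reactants: 7 (3Z)-1-methoxy-7-methyl-1,3-bis(trimethylsilyloxy)octa-1,3,6-triene; 16 methyl 4-(TBSO)-4-[2-(TBSO)-3-chloro-6-methoxy-4-methylphenyl]but-2-ynoate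
Product: 19 methyl 2-{(TBSO)[2-(TBSO)-3-chloro-6-methoxy-4-methylphenyl]methyl}-4,6-dihydroxy-3-(3-methylbut-2-enyl)benzoate (racemic), via cyclohexadiene cycloadduct 17 (not isolated), via bis(trimethylsilyl) ether 18 (not isolated)
Conditions: 7 (3 equiv), toluene, 110 °C, sealed tube; then citric acid, MeOH, 23 °C
Reagents that add atoms: none
Why: Normal-demand Diels–Alder reaction between the electron-rich bis(silyloxy)diene and the ynoate, followed by aromatisation; the closest known reaction type is the cycloaromatisation of 1-methoxy-1,3-bis(trimethylsilyloxy)buta-1,3-dienes with acetylenic esters to 2,4-dihydroxybenzoates. Bond formation is asynchronous: the nucleophilic γ-terminus of 7 (future C6') attacks the alkyne carbon β to the ester (C1') and the ketene acetal carbon (C3') then bonds to the α-carbon (C2'), so ring B closes as a six-membered carbocycle by (4+2) cycloaddition to give cyclohexa-1,4-diene 17. The required regioselectivity follows from the ester being the only acceptor on the alkyne, which is why the ketone is carried as a silyl-protected carbinol. The 3Z geometry of 7 keeps the prenyl CH2 outside the s-cis diene, and the linear alkyne holds the bulky carbinol one atom away from the bonding carbon. 17 loses methanol from C3' and the C6' hydrogen (1,4-elimination, completed by collapse of the mixed ketal on acidification) to give arene 18. Citric acid in methanol then removes the two TMS groups while the hindered TBS ethers remain. No lasting stereocentre is created: the sp3 centres of 17 vanish on aromatisation and the existing carbinol centre stays racemic. Excess diene makes up for its thermal and hydrolytic loss.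

Step 10
Reactants: 19 methyl 2-{(TBSO)[2-(TBSO)-3-chloro-6-methoxy-4-methylphenyl]methyl}-4,6-dihydroxy-3-(3-methylbut-2-enyl)benzoate
Product: 21 3-(3-chloro-2-hydroxy-6-methoxy-4-methylphenyl)-5,7-dihydroxy-4-(3-methylbut-2-enyl)-2-benzofuran-1(3H)-one (racemic), via hydroxy ester 20 (not isolated)
Conditions: Bu4NF, THF, 0 → 23 °C; then AcOH
Reagents that add atoms: none
Why: Fluoride cleaves the aryl and the benzylic silyl ether, and the freed carbinol oxygen attacks the ortho ester (5-exo-trig acyl substitution) to give the phthalide. Acidification completes the lactonisation and leaves only phenols to protect.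

Step 11
Reactants: 21 3-(3-chloro-2-hydroxy-6-methoxy-4-methylphenyl)-5,7-dihydroxy-4-(3-methylbut-2-enyl)-2-benzofuran-1(3H)-one
Product: 22 5,7-bis(TBSO)-3-[2-(TBSO)-3-chloro-6-methoxy-4-methylphenyl]-4-(3-methylbut-2-enyl)-2-benzofuran-1(3H)-one (racemic)
Conditions: t-BuMe2SiCl, imidazole, DMF, 23 → 40 °C
Reagents that add atoms: tert-butyldimethylsilyl chloride, CC(C)(C)[Si](C)(C)Cl
Why: Silylation of three phenols with no alcohol present, so the diol of the next step emerges with all phenols capped and both carbinols free.

Step 12
Reactants: 22 5,7-bis(TBSO)-3-[2-(TBSO)-3-chloro-6-methoxy-4-methylphenyl]-4-(3-methylbut-2-enyl)-2-benzofuran-1(3H)-one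
Product: 24 [2-(TBSO)-3-chloro-6-methoxy-4-methylphenyl][3,5-bis(TBSO)-2-(hydroxymethyl)-6-(3-methylbut-2-enyl)phenyl]methanol (racemic), via lactol 23 (not isolated)
Conditions: i-Bu2AlH (excess), CH2Cl2, −78 → 0 °C; aq. KNaC4H4O6 (Rochelle salt)
Reagents that add atoms: none
Why: Reduction of a lactone to the diol through the lactol aluminate; aluminium alkoxides are poor nucleophiles toward silicon, so the aryl silyl ethers should stay in place. The neutral tartrate work-up spares the acid-sensitive diol.

Step 13
Reactants: 24 [2-(TBSO)-3-chloro-6-methoxy-4-methylphenyl][3,5-bis(TBSO)-2-(hydroxymethyl)-6-(3-methylbut-2-enyl)phenyl]methanol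
Product: 26 2-[2-(TBSO)-3-chloro-6-methoxy-4-methylbenzoyl]-4,6-bis(TBSO)-3-(3-methylbut-2-enyl)benzaldehyde, via bis(alkoxysulfonium) salt 25 (not isolated)
Conditions: (COCl)2, DMSO, CH2Cl2, −78 °C; then 24; then Et3N, −78 → 0 °C
Reagents that add atoms: none
Why: Swern oxidation: both alcohols are converted into alkoxysulfonium ions before base is added, so aldehyde and ketone are released together and the hydroxy aldehyde that would close to a lactol is never present. This is the known behaviour of 1,2-bis(hydroxymethyl)arenes; aryl silyl ethers and the prenyl group are inert.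

Step 14
Reactants: 26 2-[2-(TBSO)-3-chloro-6-methoxy-4-methylbenzoyl]-4,6-bis(TBSO)-3-(3-methylbut-2-enyl)benzaldehyde
Product: 27 Pestalone F, 2-(3-chloro-2-hydroxy-6-methoxy-4-methylbenzoyl)-4,6-dihydroxy-3-(3-methylbut-2-enyl)benzaldehyde
Conditions: Bu4NF, AcOH (1:1), THF, 0 °C
Reagents that add atoms: none
Why: Fluoride cleavage of aryl silyl ethers, two of them activated by an ortho carbonyl group; the acetic acid buffer keeps the medium near neutral and thus avoids both the base-induced hydride shift of the keto aldehyde to phthalide 21 and acid-induced chroman formation.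

## Compound list

1 | methyl acetoacetate | CC(=O)CC(=O)OC | starting material
2 | prenyl bromide (1-bromo-3-methylbut-2-ene) | CC(C)=CCBr | starting material
3 | sodium lithium dianion of methyl acetoacetate | C=C([O-])C=C([O-])OC.[Na+].[Li+] | intermediate (not isolated)
4 | methyl 7-methyl-3-oxooct-6-enoate | COC(=O)CC(=O)CCC=C(C)C | intermediate
5 | methyl 7-methyl-3-(trimethylsilyloxy)octa-2,6-dienoate (2E/2Z mixture) | COC(=O)C=C(O[Si](C)(C)C)CCC=C(C)C | intermediate
6 | lithium dienolate of 5 (lithium (3Z)-1-methoxy-7-methyl-3-(trimethylsilyloxy)octa-1,3,6-trien-1-olate) | COC([O-])=C/C(O[Si](C)(C)C)=C/CC=C(C)C.[Li+] | intermediate (not isolated)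
7 | (3Z)-1-methoxy-7-methyl-1,3-bis(trimethylsilyloxy)octa-1,3,6-triene (C1=C2 geometry unassigned) | COC(O[Si](C)(C)C)=C/C(O[Si](C)(C)C)=C/CC=C(C)C | intermediate
8 | 3-methoxy-5-methylphenol | COc1cc(C)cc(O)c1 | starting material
9 | 2-chloro-5-methoxy-3-methylphenol | COc1cc(C)c(Cl)c(O)c1 | intermediate
10 | 2-chloro-6-(hydroxymethyl)-5-methoxy-3-methylphenol (present as its magnesium salt) | COc1cc(C)c(Cl)c(O)c1CO | intermediate (not isolated)
11 | 3-chloro-2-hydroxy-6-methoxy-4-methylbenzaldehyde | COc1cc(C)c(Cl)c(O)c1C=O | intermediate
12 | 2-(tert-butyldimethylsilyloxy)-3-chloro-6-methoxy-4-methylbenzaldehyde | COc1cc(C)c(Cl)c(O[Si](C)(C)C(C)(C)C)c1C=O | intermediate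
13 | methyl propiolate | C#CC(=O)OC | starting material
14 | methyl 3-lithioprop-2-ynoate | [Li+].[C-]#CC(=O)OC | intermediate (not isolated)
15 | methyl 4-[2-(tert-butyldimethylsilyloxy)-3-chloro-6-methoxy-4-methylphenyl]-4-hydroxybut-2-ynoate (racemic) | COC(=O)C#CC(O)c1c(OC)cc(C)c(Cl)c1O[Si](C)(C)C(C)(C)C | intermediate
16 | methyl 4-(tert-butyldimethylsilyloxy)-4-[2-(tert-butyldimethylsilyloxy)-3-chloro-6-methoxy-4-methylphenyl]but-2-ynoate (racemic) | COC(=O)C#CC(O[Si](C)(C)C(C)(C)C)c1c(OC)cc(C)c(Cl)c1O[Si](C)(C)C(C)(C)C | intermediate
17 | methyl 2-{(tert-butyldimethylsilyloxy)[2-(tert-butyldimethylsilyloxy)-3-chloro-6-methoxy-4-methylphenyl]methyl}-6-methoxy-3-(3-methylbut-2-enyl)-4,6-bis(trimethylsilyloxy)cyclohexa-1,4-diene-1-carboxylate (mixture of diastereomers) | COC(=O)C1=C(C(O[Si](C)(C)C(C)(C)C)c2c(OC)cc(C)c(Cl)c2O[Si](C)(C)C(C)(C)C)C(CC=C(C)C)C(O[Si](C)(C)C)=CC1(OC)O[Si](C)(C)C | intermediate (not isolated)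
18 | methyl 2-{(tert-butyldimethylsilyloxy)[2-(tert-butyldimethylsilyloxy)-3-chloro-6-methoxy-4-methylphenyl]methyl}-3-(3-methylbut-2-enyl)-4,6-bis(trimethylsilyloxy)benzoate (racemic) | COC(=O)c1c(O[Si](C)(C)C)cc(O[Si](C)(C)C)c(CC=C(C)C)c1C(O[Si](C)(C)C(C)(C)C)c1c(OC)cc(C)c(Cl)c1O[Si](C)(C)C(C)(C)C | intermediate (not isolated)
19 | methyl 2-{(tert-butyldimethylsilyloxy)[2-(tert-butyldimethylsilyloxy)-3-chloro-6-methoxy-4-methylphenyl]methyl}-4,6-dihydroxy-3-(3-methylbut-2-enyl)benzoate (racemic) | COC(=O)c1c(O)cc(O)c(CC=C(C)C)c1C(O[Si](C)(C)C(C)(C)C)c1c(OC)cc(C)c(Cl)c1O[Si](C)(C)C(C)(C)C | intermediate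
20 | methyl 2-[(3-chloro-2-hydroxy-6-methoxy-4-methylphenyl)(hydroxy)methyl]-4,6-dihydroxy-3-(3-methylbut-2-enyl)benzoate (racemic) | COC(=O)c1c(O)cc(O)c(CC=C(C)C)c1C(O)c1c(OC)cc(C)c(Cl)c1O | intermediate (not isolated)
21 | 3-(3-chloro-2-hydroxy-6-methoxy-4-methylphenyl)-5,7-dihydroxy-4-(3-methylbut-2-enyl)-2-benzofuran-1(3H)-one (racemic) | O=C1OC(c2c(OC)cc(C)c(Cl)c2O)c2c1c(O)cc(O)c2CC=C(C)C | intermediate
22 | 5,7-bis(tert-butyldimethylsilyloxy)-3-[2-(tert-butyldimethylsilyloxy)-3-chloro-6-methoxy-4-methylphenyl]-4-(3-methylbut-2-enyl)-2-benzofuran-1(3H)-one (racemic) | O=C1OC(c2c(OC)cc(C)c(Cl)c2O[Si](C)(C)C(C)(C)C)c2c1c(O[Si](C)(C)C(C)(C)C)cc(O[Si](C)(C)C(C)(C)C)c2CC=C(C)C | intermediate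
23 | 5,7-bis(tert-butyldimethylsilyloxy)-3-[2-(tert-butyldimethylsilyloxy)-3-chloro-6-methoxy-4-methylphenyl]-4-(3-methylbut-2-enyl)-1,3-dihydro-2-benzofuran-1-ol (as aluminium alkoxide; mixture of diastereomers) | OC1OC(c2c(OC)cc(C)c(Cl)c2O[Si](C)(C)C(C)(C)C)c2c1c(O[Si](C)(C)C(C)(C)C)cc(O[Si](C)(C)C(C)(C)C)c2CC=C(C)C | intermediate (not isolated)
24 | [2-(tert-butyldimethylsilyloxy)-3-chloro-6-methoxy-4-methylphenyl][3,5-bis(tert-butyldimethylsilyloxy)-2-(hydroxymethyl)-6-(3-methylbut-2-enyl)phenyl]methanol (racemic) | OCc1c(O[Si](C)(C)C(C)(C)C)cc(O[Si](C)(C)C(C)(C)C)c(CC=C(C)C)c1C(O)c1c(OC)cc(C)c(Cl)c1O[Si](C)(C)C(C)(C)C | intermediate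
25 | bis(alkoxydimethylsulfonium) dichloride of 24: both carbinol oxygens of 24 carry an S(CH3)2 cation (racemic) | C[S+](C)OCc1c(O[Si](C)(C)C(C)(C)C)cc(O[Si](C)(C)C(C)(C)C)c(CC=C(C)C)c1C(O[S+](C)C)c1c(OC)cc(C)c(Cl)c1O[Si](C)(C)C(C)(C)C.[Cl-].[Cl-] | intermediate (not isolated)
26 | 2-[2-(tert-butyldimethylsilyloxy)-3-chloro-6-methoxy-4-methylbenzoyl]-4,6-bis(tert-butyldimethylsilyloxy)-3-(3-methylbut-2-enyl)benzaldehyde | O=Cc1c(O[Si](C)(C)C(C)(C)C)cc(O[Si](C)(C)C(C)(C)C)c(CC=C(C)C)c1C(=O)c1c(OC)cc(C)c(Cl)c1O[Si](C)(C)C(C)(C)C | intermediate
27 | Pestalone F, 2-(3-chloro-2-hydroxy-6-methoxy-4-methylbenzoyl)-4,6-dihydroxy-3-(3-methylbut-2-enyl)benzaldehyde (achiral) | COc1cc(C)c(Cl)c(O)c1C(=O)c1c(C=O)c(O)cc(O)c1CC=C(C)C | target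

## Step count and risks

Total step count: 14. Longest linear sequence: 11 steps (8 to 27 through steps 4–14); the diene branch (steps 1–3) joins at step 9.

Least certain steps:

**Step 9 (key step).** Both bonding termini are substituted (prenyl CH2 on the diene, the bulky silyloxy(aryl)methyl group on the alkyne), so the bimolecular cycloaddition may be outrun by thermal decomposition or desilylation of the diene. Partial loss of the benzylic silyl ether during the acidic work-up is a lesser concern. The fallback keeps the cycloaddition for ring B but moves the crowded carbinol bond to a separate step; it sets out from 13, 7 and 12 and returns at 22. Bromination of the alkyne C–H of 13 (N-bromosuccinimide, AgNO3 cat., acetone) gives methyl 3-bromoprop-2-ynoate F1, a small dienophile. Cycloaddition of F1 with 7 and the same work-up should give methyl 2-bromo-4,6-dihydroxy-3-(3-methylbut-2-enyl)benzoate F2 with the same orientation (bromine on C1'). Silylation (t-BuMe2SiOTf, 2,6-lutidine) gives methyl 2-bromo-4,6-bis(TBSO)-3-(3-methylbut-2-enyl)benzoate F3. Bromine–magnesium exchange with i-PrMgCl·LiCl gives [3,5-bis(TBSO)-2-(methoxycarbonyl)-6-(3-methylbut-2-enyl)phenyl]magnesium chloride F4, which is added to aldehyde 12; the magnesium alkoxide closes onto the neighbouring ester and the route is rejoined at phthalide 22.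

**Step 4.** Chlorination may also occur para to the hydroxyl group (C4 of 8) or twice, because all three open positions are activated by both oxygens. The fallback sets out from 8 and returns at 9. Para-bromination (N-bromosuccinimide, MeCN, 0 °C) gives 4-bromo-3-methoxy-5-methylphenol F5 and blocks the para position. Chlorination with SO2Cl2 can then only go ortho and should prefer the site para to the methoxy group, giving 4-bromo-2-chloro-5-methoxy-3-methylphenol F6. Bromine–lithium exchange (n-BuLi, 2 equiv, THF, −78 °C; then MeOH), much faster for C–Br than for C–Cl, removes the blocking group.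

**Step 7.** The lithium acetylide may decompose before it adds to the doubly ortho-substituted aldehyde. Alternatively the aryl silyl group may migrate to the new alkoxide, after which the freed phenoxide could add to the ynoate in a conjugate cyclisation. The fallback sets out from 12 and returns at 16. Addition of HC≡CMgBr (THF, 0 °C) gives 1-[2-(TBSO)-3-chloro-6-methoxy-4-methylphenyl]prop-2-yn-1-ol F7 (racemic); no Michael acceptor is present at this stage. Silylation (t-BuMe2SiOTf, 2,6-lutidine) gives 1-(TBSO)-1-[2-(TBSO)-3-chloro-6-methoxy-4-methylphenyl]prop-2-yne F8. Deprotonation of the terminal alkyne (n-BuLi, THF, −78 °C) and acylation with methyl chloroformate give 16.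

**Step 12.** Aryl silyl groups may migrate to, or be lost at, the neighbouring alkoxides formed in the reduction, or the reduction may stop at the lactol stage. The fallback caps the phenols as ethers that cannot migrate; it sets out from 21 and returns at 27. K2CO3 and allyl bromide in DMF give 3-[3-chloro-6-methoxy-4-methyl-2-(prop-2-enyloxy)phenyl]-4-(3-methylbut-2-enyl)-5,7-bis(prop-2-enyloxy)-2-benzofuran-1(3H)-one F9. LiAlH4 in THF gives [3-chloro-6-methoxy-4-methyl-2-(prop-2-enyloxy)phenyl][2-(hydroxymethyl)-6-(3-methylbut-2-enyl)-3,5-bis(prop-2-enyloxy)phenyl]methanol F10. Swern oxidation gives 2-[3-chloro-6-methoxy-4-methyl-2-(prop-2-enyloxy)benzoyl]-3-(3-methylbut-2-enyl)-4,6-bis(prop-2-enyloxy)benzaldehyde F11. Allyl transfer to 4-MeC6H4SO2Na with catalytic Pd(PPh3)4 under neutral conditions gives 27.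

**Step 13.** The activated diaryl carbinol may ionise and close with the neighbouring hydroxymethyl group to a cyclic ether, or the two alcohols may be oxidised one after the other, which leads through the lactol back to the lactone. The fallback separates the two oxidations; it sets out from 24 and returns at 26. Selective silylation of the primary hydroxyl (Et3SiCl, imidazole, CH2Cl2, −40 °C) gives [2-(TBSO)-3-chloro-6-methoxy-4-methylphenyl]{3,5-bis(TBSO)-6-(3-methylbut-2-enyl)-2-[(triethylsilyloxy)methyl]phenyl}methanol F12. Dess–Martin oxidation of the remaining carbinol gives [2-(TBSO)-3-chloro-6-methoxy-4-methylphenyl]{3,5-bis(TBSO)-6-(3-methylbut-2-enyl)-2-[(triethylsilyloxy)methyl]phenyl}methanone F13, which cannot form a lactol. Mild acidic methanolysis (pyridinium p-toluenesulfonate, MeOH) gives [2-(TBSO)-3-chloro-6-methoxy-4-methylphenyl][3,5-bis(TBSO)-2-(hydroxymethyl)-6-(3-methylbut-2-enyl)phenyl]methanone F14, and a second Dess–Martin oxidation gives 26.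

## Further compounds

F1 | step 9 | methyl 3-bromoprop-2-ynoate | COC(=O)C#CBr
F2 | step 9 | methyl 2-bromo-4,6-dihydroxy-3-(3-methylbut-2-enyl)benzoate | COC(=O)c1c(O)cc(O)c(CC=C(C)C)c1Br
F3 | step 9 | methyl 2-bromo-4,6-bis(tert-butyldimethylsilyloxy)-3-(3-methylbut-2-enyl)benzoate | COC(=O)c1c(O[Si](C)(C)C(C)(C)C)cc(O[Si](C)(C)C(C)(C)C)c(CC=C(C)C)c1Br
F4 | step 9 | [3,5-bis(tert-butyldimethylsilyloxy)-2-(methoxycarbonyl)-6-(3-methylbut-2-enyl)phenyl]magnesium chloride (LiCl complex) | COC(=O)c1c(O[Si](C)(C)C(C)(C)C)cc(O[Si](C)(C)C(C)(C)C)c(CC=C(C)C)c1[Mg]Cl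
F5 | step 4 | 4-bromo-3-methoxy-5-methylphenol | COc1cc(O)cc(C)c1Br
F6 | step 4 | 4-bromo-2-chloro-5-methoxy-3-methylphenol | COc1cc(O)c(Cl)c(C)c1Br
F7 | step 7 | 1-[2-(tert-butyldimethylsilyloxy)-3-chloro-6-methoxy-4-methylphenyl]prop-2-yn-1-ol (racemic) | C#CC(O)c1c(OC)cc(C)c(Cl)c1O[Si](C)(C)C(C)(C)C
F8 | step 7 | 1-(tert-butyldimethylsilyloxy)-1-[2-(tert-butyldimethylsilyloxy)-3-chloro-6-methoxy-4-methylphenyl]prop-2-yne (racemic) | C#CC(O[Si](C)(C)C(C)(C)C)c1c(OC)cc(C)c(Cl)c1O[Si](C)(C)C(C)(C)C
F9 | step 12 | 3-[3-chloro-6-methoxy-4-methyl-2-(prop-2-enyloxy)phenyl]-4-(3-methylbut-2-enyl)-5,7-bis(prop-2-enyloxy)-2-benzofuran-1(3H)-one (racemic) | O=C1OC(c2c(OC)cc(C)c(Cl)c2OCC=C)c2c1c(OCC=C)cc(OCC=C)c2CC=C(C)C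
F10 | step 12 | [3-chloro-6-methoxy-4-methyl-2-(prop-2-enyloxy)phenyl][2-(hydroxymethyl)-6-(3-methylbut-2-enyl)-3,5-bis(prop-2-enyloxy)phenyl]methanol (racemic) | OCc1c(OCC=C)cc(OCC=C)c(CC=C(C)C)c1C(O)c1c(OC)cc(C)c(Cl)c1OCC=C
F11 | step 12 | 2-[3-chloro-6-methoxy-4-methyl-2-(prop-2-enyloxy)benzoyl]-3-(3-methylbut-2-enyl)-4,6-bis(prop-2-enyloxy)benzaldehyde | O=Cc1c(OCC=C)cc(OCC=C)c(CC=C(C)C)c1C(=O)c1c(OC)cc(C)c(Cl)c1OCC=C
F12 | step 13 | [2-(tert-butyldimethylsilyloxy)-3-chloro-6-methoxy-4-methylphenyl]{3,5-bis(tert-butyldimethylsilyloxy)-6-(3-methylbut-2-enyl)-2-[(triethylsilyloxy)methyl]phenyl}methanol (racemic) | CC[Si](CC)(CC)OCc1c(O[Si](C)(C)C(C)(C)C)cc(O[Si](C)(C)C(C)(C)C)c(CC=C(C)C)c1C(O)c1c(OC)cc(C)c(Cl)c1O[Si](C)(C)C(C)(C)C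
F13 | step 13 | [2-(tert-butyldimethylsilyloxy)-3-chloro-6-methoxy-4-methylphenyl]{3,5-bis(tert-butyldimethylsilyloxy)-6-(3-methylbut-2-enyl)-2-[(triethylsilyloxy)methyl]phenyl}methanone | CC[Si](CC)(CC)OCc1c(O[Si](C)(C)C(C)(C)C)cc(O[Si](C)(C)C(C)(C)C)c(CC=C(C)C)c1C(=O)c1c(OC)cc(C)c(Cl)c1O[Si](C)(C)C(C)(C)C
F14 | step 13 | [2-(tert-butyldimethylsilyloxy)-3-chloro-6-methoxy-4-methylphenyl][3,5-bis(tert-butyldimethylsilyloxy)-2-(hydroxymethyl)-6-(3-methylbut-2-enyl)phenyl]methanone | OCc1c(O[Si](C)(C)C(C)(C)C)cc(O[Si](C)(C)C(C)(C)C)c(CC=C(C)C)c1C(=O)c1c(OC)cc(C)c(Cl)c1O[Si](C)(C)C(C)(C)C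
A1 | alternative 1 | 3-[2,6-dibromo-3,5-bis(methoxymethoxy)phenyl]-4-methoxy-6-methyl-1,2-benzisoxazole | COc1cc(C)cc2onc(-c3c(Br)c(OCOC)cc(OCOC)c3Br)c12
A2 | alternative 1 | 3-methoxy-5-methyl-2-(trimethylsilyl)phenyl trifluoromethanesulfonate | COc1cc(C)cc(OS(=O)(=O)C(F)(F)F)c1[Si](C)(C)C
A3 | alternative 1 | 2,6-dibromo-3,5-bis(methoxymethoxy)benzonitrile oxide | COCOc1cc(OCOC)c(Br)c(C#[N+][O-])c1Br
A4 | alternative 2 | 2-{(tert-butyldimethylsilyloxy)[2-(tert-butyldimethylsilyloxymethyl)-3,5-bis(methoxymethoxy)-6-(3-methylbut-2-enyl)phenyl]methyl}-6-chloro-3-methoxy-5-methylphenol (racemic) | COc1cc(C)c(Cl)c(O)c1C(O[Si](C)(C)C(C)(C)C)c1c(CO[Si](C)(C)C(C)(C)C)c(OCOC)cc(OCOC)c1CC=C(C)C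
A5 | alternative 2 | 4-chloro-3-methylcyclobut-2-en-1-one (racemic) | CC1=CC(=O)C1Cl
A6 | alternative 2 | 1-(tert-butyldimethylsilyloxy)-1-[2-(tert-butyldimethylsilyloxymethyl)-3,5-bis(methoxymethoxy)-6-(3-methylbut-2-enyl)phenyl]-3-methoxyprop-2-yne (racemic) | COC#CC(O[Si](C)(C)C(C)(C)C)c1c(CO[Si](C)(C)C(C)(C)C)c(OCOC)cc(OCOC)c1CC=C(C)C
A7 | alternative 3 | 5-{(tert-butyldimethylsilyloxy)[2-(tert-butyldimethylsilyloxy)-3-chloro-6-methoxy-4-methylphenyl]methyl}-7-hydroxy-2,2-dimethyl-6-(3-methylbut-2-enyl)-4H-1,3-benzodioxin-4-one (racemic) | CC1(C)Oc2cc(O)c(CC=C(C)C)c(C(O[Si](C)(C)C(C)(C)C)c3c(OC)cc(C)c(Cl)c3O[Si](C)(C)C(C)(C)C)c2C(=O)O1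
A8 | alternative 3 | 6-{5-(tert-butyldimethylsilyloxy)-5-[2-(tert-butyldimethylsilyloxy)-3-chloro-6-methoxy-4-methylphenyl]-3-(3-methylbut-2-enyl)-2,4-dioxopentyl}-2,2-dimethyl-4H-1,3-dioxin-4-one (mixture of diastereomers) | CC1(C)OC(=O)C=C(CC(=O)C(CC=C(C)C)C(=O)C(O[Si](C)(C)C(C)(C)C)c2c(OC)cc(C)c(Cl)c2O[Si](C)(C)C(C)(C)C)O1
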